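The partner and intermediate B are the reactants of both proposed routes, one to target and one to side product, and I read the flask from that.

| setting | zeta | epsilon | delta | flask |
|---|---|---|---|---|
| starting material | 0.10 M | 0.15 M | 0.20 M | 0.20 M |
| partner | 0.20 M | 0.20 M | 0.10 M | 0.200 M |
| remark | run made earlier | run made earlier | run made earlier |  |
| time |  |  |  | 25 h |

| run | time / h | target / % | side product / % | starting material / % |
|---|---|---|---|---|
| zeta | 8.00 | 95.6 | 2.7 | 0.3 |
| zeta | 15.0 | 96.8 | 2.3 | 0.2 |
| zeta | 25.0 | 96.9 | 2.6 | 0.1 |
| zeta | 30.0 | 97.2 | 1.7 | 0 |
| epsilon | 2.50 | 65.0 | 2.1 | 0.7 |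
| epsilon | 6.00 | 89.8 | 2.3 | 0.2 |
| epsilon | 12.0 | 95.4 | 2.6 | 0 |
| epsilon | 30.0 | 97.0 | 1.8 | 0 |
| delta | 4.00 | 45.4 | 1.9 | 0.1 |
| delta | 10.0 | 48.5 | 1.7 | 0.3 |
| delta | 20.0 | 48.5 | 1.5 | 1.4 |
| delta | 30.0 | 48.4 | 2.3 | 0 |

(each reading ± 0.5 percentage points)

* ratio of target to side product at 20 min
* ratio of target to side product at 3.0 h
* ratio of target to side product at 25 h

- the numbers in the tables scatter with a standard deviation of 0.5 percentage points
- what may be going on: starting material -> intermediate A; partner + intermediate B -> target; partner + intermediate B -> side product; intermediate A <-> intermediate B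

Does the ratio change with time? If the proposed steps hold, each product forms at its own constant times [partner][intermediate B], so these concentrations cancel from the ratio of the two rates. Both products start from zero, so the ratio of their amounts equals that ratio of rates at every moment, and the same number answers each question.

What is that number? A single side product reading is poor, so I pool the 12 readings of each product. Target adds up to 924% and side product to 25.5%. This gives my selectivity factor S, the target formed per side product formed, as 36.3, with a scatter of about 2.46. The delta run alone reads 25.8, so I hold S loosely, but I commit to it at each time.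

The forecast gives 6 at 20 min, 33 at 3.0 h and 43 at 25 h, judging that the side product suggests “it tracks early starting-material turnover rather than the slow partner step”. My flat value stands above it at 20 min and below it at 25 h.

The flask gives 34.3 at 20 min, 34.3 at 3.0 h and 34.3 at 25 h.

    starting material → intermediate A (k = 0.0332 min⁻¹)
    partner + intermediate B → target (k = 0.192 M⁻¹ min⁻¹)
    partner + intermediate B → side product (k = 0.00559 M⁻¹ min⁻¹)
    intermediate A ⇌ intermediate B (K = 1.20, k = 0.0293 min⁻¹)

A neighbouring flask keeps 0.200 M of partner but is charged with 0.80 M of starting material, which makes the partner the limiting reagent. Each partner consumed gives one product, and S splits them. If the partner charge is consumed, target comes to 24.3% and side product to 0.671% of the starting material charged. At 25.0 h that flask holds 0% of its partner, with target at 24.3% and side product at 0.707%, a ratio of 34.3.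

The runs stem from a simulated flask on assumed constants, and the scatter is random.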